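**Retrosynthetic overview**
1. The C9 ketone is unveiled last, by oxidising the C9 carbinol. C8–H and C10–H are configurationally safe only while C9 is sp3.
2. The carbinol is cut at C8–C9: a lateral (vinylogous) aldol of the symmetrical ring A pyrone onto an α-chiral ring B aldehyde.
3. Key disconnection: the ring O–C bond of ring B. Ring B comes from a Roche-derived β-diketone and hexanoyl chloride by a new silicon-driven C–O cyclodehydration that leaves C10 untouched.
4. Ring A is cut at the same O–C bond: pentan-3-one plus two propanoic acids, with the triketone closing in polyphosphoric acid.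
5. Order: rings A and B are closed separately, then joined. C10 comes from (R)-Roche ester and C8 from the aldol.

Assumption (labels): the main chain runs from C1 (ethyl CH3) to C20 (pentyl CH3). Ring A is O plus C3–C7, ring B is O plus C11–C15, the stereocentres are C8 and C10, and the ketone is C9.

**Step 1**
Reactants: 1 pentan-3-one; 2 propanoic acid (2 equiv)
Product: 3 2,6-diethyl-3,5-dimethyl-4H-pyran-4-one
Conditions: polyphosphoric acid, 95 °C, 8 h
Reagents that add atoms: none
Why: In the classical polyphosphoric acid γ-pyrone synthesis, acid-mediated C-acylation of both α-carbons gives the 1,3,5-triketone, which closes ring A by C–O cyclodehydration in the same medium; no stereocentre is involved.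

**Step 2**
Reactants: 4 methyl (R)-3-hydroxy-2-methylpropanoate
Product: 5 methyl (R)-2-methyl-3-(triethylsilyloxy)propanoate
Conditions: Et3SiCl, imidazole, CH2Cl2, 0 °C to rt
Reagents that add atoms: chlorotriethylsilane, CC[Si](Cl)(CC)CC
Why: Routine silyl ether protection keeps the C9 oxygen from attacking the later polyketone, and C10 is not touched.

**Step 3**
Reactants: 1 pentan-3-one (3 equiv); 5 methyl (R)-2-methyl-3-(triethylsilyloxy)propanoate
Product: 7 (6R)-4,6-dimethyl-7-(triethylsilyloxy)heptane-3,5-dione, via lithium enolate 6 (not isolated)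
Conditions: LiN(iPr)2 (2.9 equiv), THF, −78 °C; 5, −78 to 0 °C; AcOH
Reagents that add atoms: none
Why: In this crossed Claisen condensation the excess enolate removes the acidic C12–H of the product as it forms, which drives the reaction and shields C10–H from base, so the Roche configuration is kept.

**Step 4**
Reactants: 7 (6R)-4,6-dimethyl-7-(triethylsilyloxy)heptane-3,5-dione; 8 hexanoyl chloride
Product: 13 2-[(2R)-1-hydroxypropan-2-yl]-3,5-dimethyl-6-pentyl-4H-pyran-4-one, via dilithium dianion 9 (not isolated), via bis-silyl diene 10 (not isolated), via silyl enol ether triketone 11 (not isolated), via TES-protected pyrone 12 (not isolated)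
Conditions: LiN(iPr)2 (2.1 equiv), THF, −78 to 0 °C; Me3SiCl (2.3 equiv); solvent switch to CH2Cl2; 8 (1.1 equiv), Me3SiOTf (10 mol%), 2,6-di-tert-butylpyridine (1.1 equiv), −78 to 0 °C; then 1 M HCl, THF, 0 °C
Reagents that add atoms: none
Why: Proposed new method: the cross-conjugated dianion is trapped as a 1,3-bis(silyloxy)diene whose terminal carbon C14 is C-acylated by 8 (known reactivity of such dienes, releasing Me3SiCl), Me3SiOTf then silylates the central carbonyl of the enolised product to a trioxygenated pentadienyl cation in which the C15 enol oxygen adds to C11 and the C11–OSiMe3 group leaves, so the two silyl groups carry off the lost oxygen as (Me3Si)2O (TfOH plus Me3SiCl regenerates Me3SiOTf and the hindered pyridine takes up HCl), and ring B forms by C–O bond formation under aprotic near-neutral conditions in which C11 is locked as its C11=C12 enol ether and cannot enolise towards C10, which keeps its configuration; the closest known reactions are the acid or Ph3P/CCl4 cyclodehydration of 1,3,5-triketones to γ-pyrones and Me3SiOTf-mediated cyclisations of 1,3-bis(silyl enol ethers).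

**Step 5**
Reactants: 13 2-[(2R)-1-hydroxypropan-2-yl]-3,5-dimethyl-6-pentyl-4H-pyran-4-one
Product: 14 (2S)-2-(3,5-dimethyl-4-oxo-6-pentyl-4H-pyran-2-yl)propanal
Conditions: Dess–Martin periodinane, CH2Cl2, 0 °C to rt; used at once without chromatography
Reagents that add atoms: none
Why: Dess–Martin oxidation works without amine base, so the acidic C10–H of the α-pyronyl aldehyde is not exchanged (the descriptor changes only through CIP priorities).

**Step 6**
Reactants: 3 2,6-diethyl-3,5-dimethyl-4H-pyran-4-one (1.6 equiv); 14 (2S)-2-(3,5-dimethyl-4-oxo-6-pentyl-4H-pyran-2-yl)propanal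
Product: 16 (2R,3S,4R)-2-(3,5-dimethyl-4-oxo-6-pentyl-4H-pyran-2-yl)-4-(6-ethyl-3,5-dimethyl-4-oxo-4H-pyran-2-yl)pentan-3-ol, via lithium dienolate 15 (not isolated)
Conditions: LiN(SiMe3)2 (1.5 equiv), THF, −78 °C; 14, −78 °C, 30 min; AcOH at −78 °C
Reagents that add atoms: none
Why: This is a vinylogous aldol addition of the lateral lithium dienolate (established for this pyrone): allylic strain fixes one dienolate geometry (CH3 turned away from the C6 methyl), the remote O–Li forces an open antiperiplanar Felkin–Anh transition state, and the expected product is 8,9-anti-9,10-syn with C8 and C10 methyls anti; its C9 epimer in the same anti series gives the same ketone, the 8,10-syn isomers are removed by chromatography, and any enolised 14 is inert at −78 °C and costs yield but not purity.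

**Step 7**
Reactants: 16 (2R,3S,4R)-2-(3,5-dimethyl-4-oxo-6-pentyl-4H-pyran-2-yl)-4-(6-ethyl-3,5-dimethyl-4-oxo-4H-pyran-2-yl)pentan-3-ol
Product: 17 (2S,4S)-2-(3,5-dimethyl-4-oxo-6-pentyl-4H-pyran-2-yl)-4-(6-ethyl-3,5-dimethyl-4-oxo-4H-pyran-2-yl)pentan-3-one
Conditions: Dess–Martin periodinane, CH2Cl2, 0 °C to rt; short silica filtration
Reagents that add atoms: none
Why: Dess–Martin oxidation removes the C9 stereocentre under non-basic conditions, so the now labile C8 and C10 centres keep their geometry and both become S by CIP priority change.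

**Compound list**
1 | pentan-3-one | CCC(=O)CC | starting material
2 | propanoic acid | CCC(=O)O | starting material
3 | 2,6-diethyl-3,5-dimethyl-4H-pyran-4-one (ring A block) | CCc1oc(CC)c(C)c(=O)c1C | intermediate
4 | methyl (R)-3-hydroxy-2-methylpropanoate ((R)-Roche ester) | COC(=O)[C@H](C)CO | starting material
5 | methyl (R)-2-methyl-3-(triethylsilyloxy)propanoate | COC(=O)[C@H](C)CO[Si](CC)(CC)CC | intermediate
6 | lithium pent-2-en-3-olate | [Li+].CC=C([O-])CC | intermediate
7 | (6R)-4,6-dimethyl-7-(triethylsilyloxy)heptane-3,5-dione (C4 epimers, partly enolised) | CCC(=O)C(C)C(=O)[C@H](C)CO[Si](CC)(CC)CC | intermediate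
8 | hexanoyl chloride | CCCCCC(=O)Cl | starting material
9 | dilithium (6R)-4,6-dimethyl-7-(triethylsilyloxy)hepta-2,4-diene-3,5-diolate | [Li+].[Li+].CC=C([O-])C(C)=C([O-])[C@H](C)CO[Si](CC)(CC)CC | intermediate
10 | (6R)-4,6-dimethyl-7-(triethylsilyloxy)-3,5-bis(trimethylsilyloxy)hepta-2,4-diene | CC=C(O[Si](C)(C)C)C(C)=C(O[Si](C)(C)C)[C@H](C)CO[Si](CC)(CC)CC | intermediate
11 | (2R)-2,4,6-trimethyl-1-(triethylsilyloxy)-3-(trimethylsilyloxy)dodec-3-ene-5,7-dione (C6 epimers) | CCCCCC(=O)C(C)C(=O)C(C)=C(O[Si](C)(C)C)[C@H](C)CO[Si](CC)(CC)CC | intermediate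
12 | 3,5-dimethyl-6-pentyl-2-[(2R)-1-(triethylsilyloxy)propan-2-yl]-4H-pyran-4-one | CCCCCc1oc([C@H](C)CO[Si](CC)(CC)CC)c(C)c(=O)c1C | intermediate
13 | 2-[(2R)-1-hydroxypropan-2-yl]-3,5-dimethyl-6-pentyl-4H-pyran-4-one | CCCCCc1oc([C@H](C)CO)c(C)c(=O)c1C | intermediate
14 | (2S)-2-(3,5-dimethyl-4-oxo-6-pentyl-4H-pyran-2-yl)propanal | CCCCCc1oc([C@H](C)C=O)c(C)c(=O)c1C | intermediate
15 | lithium (2Z)-6-ethyl-2-ethylidene-3,5-dimethyl-2H-pyran-4-olate | [Li+].C/C=C1\OC(CC)=C(C)C([O-])=C1C | intermediate
16 | (2R,3S,4R)-2-(3,5-dimethyl-4-oxo-6-pentyl-4H-pyran-2-yl)-4-(6-ethyl-3,5-dimethyl-4-oxo-4H-pyran-2-yl)pentan-3-ol | CCCCCc1oc([C@H](C)[C@@H](O)[C@@H](C)c2oc(CC)c(C)c(=O)c2C)c(C)c(=O)c1C | intermediate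
17 | (2S,4S)-2-(3,5-dimethyl-4-oxo-6-pentyl-4H-pyran-2-yl)-4-(6-ethyl-3,5-dimethyl-4-oxo-4H-pyran-2-yl)pentan-3-one | CCCCCc1oc([C@H](C)C(=O)[C@@H](C)c2oc(CC)c(C)c(=O)c2C)c(C)c(=O)c1C | target

**Step count**
Total steps: 7. Longest linear sequence: 6 (steps 2 to 7, from 4). Step 1 is a one-step side branch.

**Steps most likely to fail**

Step 4 (the new method). The risks are O-acylation of the diene, early loss of the triethylsilyl group, and a sluggish silicon-driven closure. The fallback sets out from 7 and comes back at 12, using an aldol, oxidation and dehydration sequence in place of acylation and silyl closure. The dianion of 7 (LiN(iPr)2, 2.1 equiv) is added to hexanal to give the δ-hydroxy-β-diketone (2R)-7-hydroxy-2,4,6-trimethyl-1-(triethylsilyloxy)dodecane-3,5-dione F1. Dess–Martin oxidation then gives the free triketone (2R)-2,4,6-trimethyl-1-(triethylsilyloxy)dodecane-3,5,7-trione F2. The established neutral Ph3P/CCl4 dehydration of 1,3,5-triketones closes ring B to 12, and dilute HCl in THF gives 13.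

Step 6. The risks are a modest C8 selectivity in the open transition state and enolisation of 14. The fallback sets out from 14 and comes back at 17. It sets C8 by auxiliary control and builds ring A afterwards.
- The TiCl4/iPr2NEt/N-methylpyrrolidinone enolate of commercial (R)-4-benzyl-3-propanoyl-1,3-thiazolidine-2-thione adds to 14 in an Evans-syn aldol. This gives (R)-4-benzyl-3-[(2R,3S,4R)-4-(3,5-dimethyl-4-oxo-6-pentyl-4H-pyran-2-yl)-3-hydroxy-2-methylpentanoyl]-1,3-thiazolidine-2-thione F3.
- Et3SiOTf and 2,6-lutidine give its C9 triethylsilyl ether F4.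
- The dianion of commercial 4-methylheptane-3,5-dione (LiN(iPr)2) displaces the auxiliary to give the triketone 3,5-dimethyl-6-pentyl-2-[(2R,3S,4R)-4,6,8-trimethyl-5,7,9-trioxo-3-(triethylsilyloxy)undecan-2-yl]-4H-pyran-4-one F5.
- Ph3P/CCl4 closes ring A to the silyl-protected bis-pyrone F6.
- HF·pyridine frees the (2R,3R,4R)-carbinol F7, the C9 epimer of 16, and Dess–Martin oxidation gives 17.

Step 3. The risks are slow acylation of a hindered ketone enolate by the ester, with α-deprotonation or β-elimination of 5. The fallback sets out from 5 and comes back at 7, using an aldehyde aldol and oxidation in place of the Claisen condensation. iBu2AlH at −78 °C gives (R)-2-methyl-3-(triethylsilyloxy)propanal F8. The lithium enolate of 1 adds at −78 °C to give (6R)-5-hydroxy-4,6-dimethyl-7-(triethylsilyloxy)heptan-3-one F9. Dess–Martin oxidation gives 7.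

**Further compounds**
F1 | step 4 | (2R)-7-hydroxy-2,4,6-trimethyl-1-(triethylsilyloxy)dodecane-3,5-dione | CCCCCC(O)C(C)C(=O)C(C)C(=O)[C@H](C)CO[Si](CC)(CC)CC
F2 | step 4 | (2R)-2,4,6-trimethyl-1-(triethylsilyloxy)dodecane-3,5,7-trione | CCCCCC(=O)C(C)C(=O)C(C)C(=O)[C@H](C)CO[Si](CC)(CC)CC
F3 | step 6 | (R)-4-benzyl-3-[(2R,3S,4R)-4-(3,5-dimethyl-4-oxo-6-pentyl-4H-pyran-2-yl)-3-hydroxy-2-methylpentanoyl]-1,3-thiazolidine-2-thione | CCCCCc1oc([C@H](C)[C@H](O)[C@@H](C)C(=O)N2[C@H](Cc3ccccc3)CSC2=S)c(C)c(=O)c1C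
F4 | step 6 | C9 triethylsilyl ether of F3 | CCCCCc1oc([C@H](C)[C@H](O[Si](CC)(CC)CC)[C@@H](C)C(=O)N2[C@H](Cc3ccccc3)CSC2=S)c(C)c(=O)c1C
F5 | step 6 | 3,5-dimethyl-6-pentyl-2-[(2R,3S,4R)-4,6,8-trimethyl-5,7,9-trioxo-3-(triethylsilyloxy)undecan-2-yl]-4H-pyran-4-one | CCCCCc1oc([C@H](C)[C@H](O[Si](CC)(CC)CC)[C@@H](C)C(=O)C(C)C(=O)C(C)C(=O)CC)c(C)c(=O)c1C
F6 | step 6 | (2R,3R,4R)-bis-pyrone C9 triethylsilyl ether | CCCCCc1oc([C@H](C)[C@H](O[Si](CC)(CC)CC)[C@@H](C)c2oc(CC)c(C)c(=O)c2C)c(C)c(=O)c1C
F7 | step 6 | (2R,3R,4R)-2-(3,5-dimethyl-4-oxo-6-pentyl-4H-pyran-2-yl)-4-(6-ethyl-3,5-dimethyl-4-oxo-4H-pyran-2-yl)pentan-3-ol | CCCCCc1oc([C@H](C)[C@H](O)[C@@H](C)c2oc(CC)c(C)c(=O)c2C)c(C)c(=O)c1C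
F8 | step 3 | (R)-2-methyl-3-(triethylsilyloxy)propanal | O=C[C@H](C)CO[Si](CC)(CC)CC
F9 | step 3 | (6R)-5-hydroxy-4,6-dimethyl-7-(triethylsilyloxy)heptan-3-one | CCC(=O)C(C)C(O)[C@H](C)CO[Si](CC)(CC)CC
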